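The depside is cut at its ester into a ring A acid and a ring B phenol. Ring A is then cut at two neighbouring bonds, C1–CO2H and C2–heptyl. Since C1 also adjoins the C6 methoxy carbon, the ring maps onto 3,5-dimethoxybenzyne, whose OMe-flanked carbon takes the electrophile and whose remote carbon takes the nucleophile. One flask operation (iodine–magnesium exchange, triflate loss, heptyl Grignard addition, CO2 trapping) therefore installs the alkyl chain and the carboxyl with the required orientation. The precursor is 2-iodo-3,5-dimethoxyphenyl triflate, two steps from symmetric 3,5-dimethoxyphenol. Ring B comes from olivetolic acid as a benzyl ester with only the 4-OH free; TFAA-mediated esterification and hydrogenolysis finish the synthesis.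

Key step: step 4

Remark: ring A is numbered from the carbonyl-bearing carbon (C1), with heptyl on C2 and methoxy groups on C4 and C6; the target contains no stereocentre, so none has to be set.

Step 1
Reactants: 1 3,5-dimethoxyphenol
Product: 2 2-iodo-3,5-dimethoxyphenol
Conditions: NIS (1.0 equiv), CH2Cl2, −20 to 0 °C, dark
Reagents that add atoms: N-iodosuccinimide, O=C1CCC(=O)N1I
Why: Electrophilic aromatic iodination, in which the hydroxyl is the strongest activator and the site between OH and OMe is less crowded than the site between the two OMe groups, so mono-iodination ortho to the hydroxyl should dominate and any 4-iodo isomer should be separable by chromatography.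

Step 2
Reactants: 2 2-iodo-3,5-dimethoxyphenol
Product: 3 2-iodo-3,5-dimethoxyphenyl trifluoromethanesulfonate
Conditions: Tf2O, pyridine, CH2Cl2, 0 °C
Reagents that add atoms: trifluoromethanesulfonic anhydride, O=S(=O)(OS(=O)(=O)C(F)(F)F)C(F)(F)F
Why: O-sulfonylation of a phenol with triflic anhydride and an amine base is routine and tolerates the aryl iodide and the methyl ethers.

Step 3
Reactants: 4 1-bromoheptane
Product: 5 heptylmagnesium bromide (THF solution, titrated before use)
Conditions: Mg turnings, cat. I2, THF, 25–50 °C
Reagents that add atoms: magnesium, [Mg]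
Why: Grignard formation by oxidative insertion of magnesium into a primary alkyl bromide.

Step 4
Reactants: 3 2-iodo-3,5-dimethoxyphenyl trifluoromethanesulfonate; 5 heptylmagnesium bromide (about 3 equiv); 6 carbon dioxide
Product: 10 2-heptyl-4,6-dimethoxybenzoic acid, via magnesiated triflate 7 (not isolated), via 3,5-dimethoxybenzyne 8 (not isolated), via aryl Grignard 9 (not isolated)
Conditions: 3 added slowly to 5 (3 equiv), THF, −78 → 0 °C; then dry CO2 (6), −40 °C → rt; aq HCl
Reagents that add atoms: none
Why: The iodide of 3, activated by the flanking triflate and methoxy groups, should undergo iodine–magnesium exchange with the first equivalent of 5 to give 7, which loses magnesium triflate at once to form aryne 8. A second equivalent of 5 adds across the strained triple bond (aryne carbomagnesiation) to give 9, which CO2 carboxylates; the closest known reaction type is aryne generation from 2-haloaryl sulfonates by halogen–magnesium exchange, followed by Grignard addition and electrophile quench. No ring is closed and no stereocentre is formed. The selectivity needed is regiochemical: the methoxy group next to the triple bond is σ-withdrawing and distorts the aryne, so the carbon remote from it is the more electrophilic, and attack there places the carbanion beside oxygen, where induction and Mg–O chelation stabilise it. Using 5 itself for the exchange means that no second carbon nucleophile competes for the aryne, and slow addition of 3 to excess 5 keeps 8 dilute so that 7 and 9 should not add to it.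

Step 5
Reactants: 11 olivetolic acid (2,4-dihydroxy-6-pentylbenzoic acid)
Product: 12 benzyl 2,4-dihydroxy-6-pentylbenzoate
Conditions: BnBr (1.05 equiv), KHCO3, DMF, rt
Reagents that add atoms: benzyl bromide, BrCc1ccccc1
Why: SN2 alkylation of the carboxylate, since bicarbonate deprotonates only the acid and leaves both phenols untouched, and room temperature avoids decarboxylation of the β-resorcylic acid.

Step 6
Reactants: 12 benzyl 2,4-dihydroxy-6-pentylbenzoate
Product: 13 benzyl 4-(allyloxy)-2-hydroxy-6-pentylbenzoate
Conditions: allyl bromide (1.05 equiv), K2CO3, acetone, rt to 40 °C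
Reagents that add atoms: allyl bromide, C=CCBr
Why: Williamson etherification that should be selective for the 4-OH, because the 2-OH is hydrogen-bonded to the ester carbonyl and flanked by the ester while the 4-OH is the more acidic and unhindered.

Step 7
Reactants: 13 benzyl 4-(allyloxy)-2-hydroxy-6-pentylbenzoate
Product: 14 benzyl 4-(allyloxy)-2-methoxy-6-pentylbenzoate
Conditions: MeI (excess), K2CO3, DMF, 40–50 °C
Reagents that add atoms: iodomethane, CI
Why: Williamson O-methylation of the remaining chelated phenol, which a polar aprotic solvent and excess methyl iodide should drive to completion without affecting the allyl ether or the hindered benzyl ester.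

Step 8
Reactants: 14 benzyl 4-(allyloxy)-2-methoxy-6-pentylbenzoate
Product: 15 benzyl 4-hydroxy-2-methoxy-6-pentylbenzoate
Conditions: Pd(PPh3)4 (cat.), morpholine, THF, rt
Reagents that add atoms: none
Why: Tsuji–Trost deallylation, in which Pd(0) ionises the aryl allyl ether to a π-allyl complex that morpholine captures, while the benzyl ester and methyl ether are inert.

Step 9
Reactants: 10 2-heptyl-4,6-dimethoxybenzoic acid; 15 benzyl 4-hydroxy-2-methoxy-6-pentylbenzoate
Product: 17 benzyl 4-[(2-heptyl-4,6-dimethoxybenzoyl)oxy]-2-methoxy-6-pentylbenzoate, via mixed trifluoroacetic anhydride 16 (not isolated)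
Conditions: TFAA, toluene, rt
Reagents that add atoms: none
Why: Depside esterification through the mixed anhydride, where the electron-rich 2,6-disubstituted acid ionises readily to a stabilised, sterically small acylium species that the free 4-OH of 15 should capture, while the hindered benzyl ester of 15 stays intact.

Step 10
Reactants: 17 benzyl 4-[(2-heptyl-4,6-dimethoxybenzoyl)oxy]-2-methoxy-6-pentylbenzoate
Product: 18 4-[(2-heptyl-4,6-dimethoxybenzoyl)oxy]-2-methoxy-6-pentylbenzoic acid (target)
Conditions: H2 (1 atm), 10% Pd/C, EtOAc, rt
Reagents that add atoms: none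
Why: Catalytic hydrogenolysis of the benzyl ester, which leaves the aryl ester linkage, the methyl ethers and the alkyl chains unchanged.

Compound list
1 | 3,5-dimethoxyphenol | COc1cc(O)cc(OC)c1 | starting material
2 | 2-iodo-3,5-dimethoxyphenol | COc1cc(OC)c(I)c(O)c1 | intermediate
3 | 2-iodo-3,5-dimethoxyphenyl trifluoromethanesulfonate | COc1cc(OC)c(I)c(OS(=O)(=O)C(F)(F)F)c1 | intermediate
4 | 1-bromoheptane | CCCCCCCBr | starting material
5 | heptylmagnesium bromide | CCCCCCC[Mg]Br | intermediate
6 | carbon dioxide | O=C=O | starting material
7 | 2-(bromomagnesio)-3,5-dimethoxyphenyl trifluoromethanesulfonate (magnesiated triflate, not isolated) | COc1cc(OC)c([Mg]Br)c(OS(=O)(=O)C(F)(F)F)c1 | intermediate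
8 | 3,5-dimethoxybenzyne (not isolated) | COC1=CC(OC)=CC#C1 | intermediate
9 | (2-heptyl-4,6-dimethoxyphenyl)magnesium bromide (aryl Grignard, not isolated) | CCCCCCCc1cc(OC)cc(OC)c1[Mg]Br | intermediate
10 | 2-heptyl-4,6-dimethoxybenzoic acid | CCCCCCCc1cc(OC)cc(OC)c1C(=O)O | intermediate
11 | olivetolic acid (2,4-dihydroxy-6-pentylbenzoic acid) | CCCCCc1cc(O)cc(O)c1C(=O)O | starting material
12 | benzyl 2,4-dihydroxy-6-pentylbenzoate | CCCCCc1cc(O)cc(O)c1C(=O)OCc1ccccc1 | intermediate
13 | benzyl 4-(allyloxy)-2-hydroxy-6-pentylbenzoate | CCCCCc1cc(OCC=C)cc(O)c1C(=O)OCc1ccccc1 | intermediate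
14 | benzyl 4-(allyloxy)-2-methoxy-6-pentylbenzoate | CCCCCc1cc(OCC=C)cc(OC)c1C(=O)OCc1ccccc1 | intermediate
15 | benzyl 4-hydroxy-2-methoxy-6-pentylbenzoate | CCCCCc1cc(O)cc(OC)c1C(=O)OCc1ccccc1 | intermediate
16 | 2-heptyl-4,6-dimethoxybenzoic trifluoroacetic anhydride (not isolated) | CCCCCCCc1cc(OC)cc(OC)c1C(=O)OC(=O)C(F)(F)F | intermediate
17 | benzyl 4-[(2-heptyl-4,6-dimethoxybenzoyl)oxy]-2-methoxy-6-pentylbenzoate | CCCCCCCc1cc(OC)cc(OC)c1C(=O)Oc1cc(CCCCC)c(C(=O)OCc2ccccc2)c(OC)c1 | intermediate
18 | 4-[(2-heptyl-4,6-dimethoxybenzoyl)oxy]-2-methoxy-6-pentylbenzoic acid | CCCCCCCc1cc(OC)cc(OC)c1C(=O)Oc1cc(CCCCC)c(C(=O)O)c(OC)c1 | target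

Total step count: 10.
Longest linear sequence: 6 steps (11 → 12 → 13 → 14 → 15 → 17 → 18). The ring A branch (1 → 2 → 3 → 10 → 17 → 18) is 5 steps, and step 3 is a one-step side branch.

Steps most likely to fail

1. Step 4. The Grignard reagent may attack sulfur of the triflate and cleave the S–O bond instead of exchanging the iodide. The exchange may be incomplete. The aryne may be captured by the aryl magnesium species present and give biaryls. Excess reagent is carboxylated to octanoic acid, which must be removed from the product. Fallback, setting out from 5: nickel-catalysed Kumada coupling (Ni(dppp)Cl2, THF) with commercial 1-bromo-3,5-dimethoxybenzene should give 1-heptyl-3,5-dimethoxybenzene F1. Vilsmeier–Haack formylation (POCl3, DMF) at the position ortho to the chain and para to a methoxy group should give 2-heptyl-4,6-dimethoxybenzaldehyde F2, separable from the minor symmetrical isomer. Pinnick oxidation (NaClO2, NaH2PO4, 2-methyl-2-butene, t-BuOH/H2O) returns to the route at 10.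

2. Step 1. Iodination may go partly to the position between the two methoxy groups, or proceed twice, which would lower the supply of the ortho-iodophenol. Fallback, setting out from 1: protection with MOMCl and i-Pr2NEt gives 1,3-dimethoxy-5-(methoxymethoxy)benzene F3. Directed ortho-lithiation (n-BuLi, THF, 0 °C) at the cooperative site between the better-coordinating acetal oxygen and a methoxy group, then quenching with I2, should give 2-iodo-1,5-dimethoxy-3-(methoxymethoxy)benzene F4. Acetal cleavage with HCl in MeOH returns to the route at 2.

3. Step 9. O-acylation of the para-ester-deactivated phenol by the doubly ortho-substituted acid may be slow, and trifluoroacetylation of the phenol or Friedel–Crafts C-acylation of an electron-rich ring may compete. Fallback, setting out from 10: oxalyl chloride with catalytic DMF in CH2Cl2 gives the isolated 2-heptyl-4,6-dimethoxybenzoyl chloride F5. This is coupled with 15 under nucleophilic catalysis (Et3N, DMAP, CH2Cl2, rt to 40 °C), returning to the route at 17.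

Further compounds
F1 | step 4 | 1-heptyl-3,5-dimethoxybenzene | CCCCCCCc1cc(OC)cc(OC)c1
F2 | step 4 | 2-heptyl-4,6-dimethoxybenzaldehyde | CCCCCCCc1cc(OC)cc(OC)c1C=O
F3 | step 1 | 1,3-dimethoxy-5-(methoxymethoxy)benzene | COCOc1cc(OC)cc(OC)c1
F4 | step 1 | 2-iodo-1,5-dimethoxy-3-(methoxymethoxy)benzene | COCOc1cc(OC)cc(OC)c1I
F5 | step 9 | 2-heptyl-4,6-dimethoxybenzoyl chloride | CCCCCCCc1cc(OC)cc(OC)c1C(Cl)=O
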